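**Plan**
- Retrosynthesis: cut the two depside ester C–O bonds (ring C carbonyl to O4 of ring B, ring B carbonyl to O4 of ring A), then, inside ring B, the C1–C6 and C3–C4 bonds.
- Ring B has its carboxyl on C1, oxygen on C2 and C4, and methyl on C3, C5 and C6. This is a masked 2,4-dioxocyclohexane-1-carboxylate: methyl 3-oxopentanoate supplies C1, C2, C3 and the C3 methyl, and methyl tiglate supplies C4, C5, C6 and their two methyls.
- Forward: a Michael–Claisen annulation closes ring B as a dione (step 1) and bromination–dehydrobromination makes it aromatic (step 2). Rings A and C both come from 2,5-dimethylresorcinol through one formylated intermediate.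
- Chain assembly: ring C acid onto O4 of ring B (this ester also serves as the O4 protecting group), O2 methylation, release of the ring B acid, ester to O4 of the ring A aldehyde, O2 methylation, CHO to CO2H, debenzylation.
- Stereochemistry: the target has no stereocentre; the four centres of the dione arise as a mixture and vanish on aromatisation.

Key step: step 1

Remark on the chemistry: dione 4 is drawn as its triketo tautomer although enol forms will dominate, and its diastereomers are carried on together. Methyl tiglate is taken as the (E) isomer; its geometry has no consequence.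

**Step 1**
Reactants: 1 methyl 3-oxopentanoate; 2 methyl tiglate (methyl (E)-2-methylbut-2-enoate)
Product: 4 methyl 3,5,6-trimethyl-2,4-dioxocyclohexane-1-carboxylate (diastereomer mixture), via Michael adduct 3 (not isolated)
Conditions: NaOMe (1.2 equiv), MeOH, reflux, 48 h; then 2 M HCl, 0 °C
Reagents that add atoms: none
Why: Methoxide deprotonates the doubly activated C2 methylene of 1, this enolate adds to the β-carbon of 2 (Michael addition, ring bond C1–C6) to give 3, and after proton transfer the enolate on the propanoyl side attacks the tiglate ester carbonyl with loss of methoxide (Claisen condensation, ring bond C3–C4). The closest known reaction type is the alkoxide-mediated Michael–Claisen condensation of 3-oxo esters with crotonates that gives dihydroresorcylates, for which an α-methylated acceptor is expected to react more slowly, hence the long reflux. The one ring closes in a 6-(enolendo)-exo-trig mode. Four sp3 centres (C1, C3, C5, C6) arise without control, and none needs control because step 2 flattens all of them. The selectivity needed is Michael attack through C2 and closure through the γ-carbon: the first is secured by the much higher acidity of the position between two carbonyls, the second because only the γ-enolate can reach the distal ester through a six-membered transition state. The reversible steps are pulled forward by deprotonation of the product dione, a vinylogous acid, and methoxide matches both methyl esters so that ester exchange is degenerate.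

**Step 2**
Reactants: 4 methyl 3,5,6-trimethyl-2,4-dioxocyclohexane-1-carboxylate
Product: 7 methyl 2,4-dihydroxy-3,5,6-trimethylbenzoate, via C3 bromodione 5 (not isolated), via C5 bromodione 6 (not isolated)
Conditions: Br2 (1.05 equiv), DMF, 0 °C; then 80 °C
Reagents that add atoms: none
Why: Bromination–dehydrobromination, the classical aromatisation of dihydroresorcylates: bromine first attacks the enolised dione at C3, this blocked bromide passes its halogen on under HBr to the enolisable C5, loss of HBr across C5–C6 gives a cyclohexadienone that tautomerises to the arene, and since every ring carbon is substituted no nuclear bromination can follow.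

**Step 3**
Reactants: 8 2,5-dimethylresorcinol
Product: 10 2,4-dihydroxy-3,6-dimethylbenzaldehyde, via aryl iminium chloride 9 (not isolated)
Conditions: POCl3 (1.2 equiv), DMF, MeCN, 0 °C to rt; then H2O, 50 °C
Reagents that add atoms: N,N-dimethylformamide, CN(C)C=O; water, O
Why: Vilsmeier–Haack formylation, in which the two free ring positions are equivalent and each lies ortho to one hydroxyl and para to the other, so a single aldehyde should form and the iminium group switches off a second attack.

**Step 4**
Reactants: 10 2,4-dihydroxy-3,6-dimethylbenzaldehyde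
Product: 11 2,4-bis(benzyloxy)-3,6-dimethylbenzaldehyde
Conditions: BnBr (2.5 equiv), K2CO3, DMF, 60 °C
Reagents that add atoms: benzyl bromide, BrCc1ccccc1
Why: Williamson ether synthesis on both phenols, the warm DMF being needed for the hydroxyl chelated to the formyl group.

**Step 5**
Reactants: 11 2,4-bis(benzyloxy)-3,6-dimethylbenzaldehyde
Product: 12 2,4-bis(benzyloxy)-3,6-dimethylbenzoic acid
Conditions: NaClO2, NaH2PO4, 2-methyl-2-butene, t-BuOH/THF/H2O, rt
Reagents that add atoms: sodium chlorite, [Na+].[O-]Cl=O
Why: Pinnick oxidation, which is insensitive to the two ortho substituents, while the alkene scavenger removes hypochlorous acid before it can chlorinate the free C5 position of the electron-rich ring.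

**Step 6**
Reactants: 12 2,4-bis(benzyloxy)-3,6-dimethylbenzoic acid; 7 methyl 2,4-dihydroxy-3,5,6-trimethylbenzoate
Product: 14 methyl 4-{[2,4-bis(benzyloxy)-3,6-dimethylbenzoyl]oxy}-2-hydroxy-3,5,6-trimethylbenzoate, via mixed trifluoroacetic anhydride 13 (not isolated)
Conditions: 12, (CF3CO)2O (1.2 equiv), toluene, rt, 30 min; then 7, rt
Reagents that add atoms: none
Why: Mixed-anhydride esterification of a hindered acid, in which the electron-rich 2,6-disubstituted acid ionises to a slim acylium ion that can reach the O4 hydroxyl between two methyl groups, while the O2 hydroxyl is hydrogen-bonded to the ester carbonyl and stays free.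

**Step 7**
Reactants: 14 methyl 4-{[2,4-bis(benzyloxy)-3,6-dimethylbenzoyl]oxy}-2-hydroxy-3,5,6-trimethylbenzoate
Product: 15 methyl 4-{[2,4-bis(benzyloxy)-3,6-dimethylbenzoyl]oxy}-2-methoxy-3,5,6-trimethylbenzoate
Conditions: MeI (3 equiv), K2CO3, DMF, 50 °C
Reagents that add atoms: iodomethane, CI
Why: Williamson methylation of the only free hydroxyl, the depside ester being shielded from carbonate by the two ortho substituents of its acyl ring.

**Step 8**
Reactants: 15 methyl 4-{[2,4-bis(benzyloxy)-3,6-dimethylbenzoyl]oxy}-2-methoxy-3,5,6-trimethylbenzoate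
Product: 16 4-{[2,4-bis(benzyloxy)-3,6-dimethylbenzoyl]oxy}-2-methoxy-3,5,6-trimethylbenzoic acid
Conditions: LiI (anhydrous, 8 equiv), EtOAc, reflux, N2 sweep; then 1 M HCl
Reagents that add atoms: none
Why: SN2 dealkylation of a methyl ester by iodide (O–alkyl cleavage), which attacks the unhindered methyl carbon and not the blocked carbonyl; the aryl ester offers no alkyl carbon, and the aryl ethers would have to expel far poorer phenoxide leaving groups.

**Step 9**
Reactants: 16 4-{[2,4-bis(benzyloxy)-3,6-dimethylbenzoyl]oxy}-2-methoxy-3,5,6-trimethylbenzoic acid; 10 2,4-dihydroxy-3,6-dimethylbenzaldehyde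
Product: 18 4-formyl-3-hydroxy-2,5-dimethylphenyl 4-{[2,4-bis(benzyloxy)-3,6-dimethylbenzoyl]oxy}-2-methoxy-3,5,6-trimethylbenzoate, via mixed trifluoroacetic anhydride 17 (not isolated)
Conditions: 16, (CF3CO)2O (1.2 equiv), toluene, rt, 30 min; then 10, rt
Reagents that add atoms: none
Why: The same mixed-anhydride esterification, selective for the 4-hydroxyl of 10 because the 2-hydroxyl is chelated to the formyl group, which also deactivates the free ring position toward C-acylation.

**Step 10**
Reactants: 18 4-formyl-3-hydroxy-2,5-dimethylphenyl 4-{[2,4-bis(benzyloxy)-3,6-dimethylbenzoyl]oxy}-2-methoxy-3,5,6-trimethylbenzoate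
Product: 19 4-formyl-3-methoxy-2,5-dimethylphenyl 4-{[2,4-bis(benzyloxy)-3,6-dimethylbenzoyl]oxy}-2-methoxy-3,5,6-trimethylbenzoate
Conditions: MeI (3 equiv), K2CO3, DMF, rt
Reagents that add atoms: iodomethane, CI
Why: Williamson methylation of the one remaining hydroxyl, both aryl esters being protected from carbonate by two ortho substituents on their acyl rings.

**Step 11**
Reactants: 19 4-formyl-3-methoxy-2,5-dimethylphenyl 4-{[2,4-bis(benzyloxy)-3,6-dimethylbenzoyl]oxy}-2-methoxy-3,5,6-trimethylbenzoate
Product: 20 4-[(4-{[2,4-bis(benzyloxy)-3,6-dimethylbenzoyl]oxy}-2-methoxy-3,5,6-trimethylbenzoyl)oxy]-2-methoxy-3,6-dimethylbenzoic acid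
Conditions: NaClO2, NaH2PO4, 2-methyl-2-butene, t-BuOH/THF/H2O, rt
Reagents that add atoms: sodium chlorite, [Na+].[O-]Cl=O
Why: Pinnick oxidation turns the formyl group, kept until now as a masked carboxyl, into the ring A acid under buffered conditions that leave aryl esters and benzyl ethers alone.

**Step 12**
Reactants: 20 4-[(4-{[2,4-bis(benzyloxy)-3,6-dimethylbenzoyl]oxy}-2-methoxy-3,5,6-trimethylbenzoyl)oxy]-2-methoxy-3,6-dimethylbenzoic acid
Product: 21 4-({4-[(2,4-dihydroxy-3,6-dimethylbenzoyl)oxy]-2-methoxy-3,5,6-trimethylbenzoyl}oxy)-2-methoxy-3,6-dimethylbenzoic acid (CNP0425440.0)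
Conditions: H2 (1 atm), 10% Pd/C, EtOAc, rt
Reagents that add atoms: none
Why: Hydrogenolysis of the two benzyl ethers over palladium on carbon, to which aryl esters, aryl methyl ethers and the carboxylic acid are inert.

**Compound list**
1 | methyl 3-oxopentanoate | CCC(=O)CC(=O)OC | starting material
2 | methyl tiglate, methyl (E)-2-methylbut-2-enoate | C/C=C(\C)C(=O)OC | starting material
3 | dimethyl 2,3-dimethyl-4-propanoylpentanedioate (Michael adduct, diastereomer mixture, not isolated) | CCC(=O)C(C(=O)OC)C(C)C(C)C(=O)OC | intermediate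
4 | methyl 3,5,6-trimethyl-2,4-dioxocyclohexane-1-carboxylate (diastereomer mixture) | COC(=O)C1C(C)C(C)C(=O)C(C)C1=O | intermediate
5 | methyl 3-bromo-3,5,6-trimethyl-2,4-dioxocyclohexane-1-carboxylate (diastereomer mixture, not isolated) | COC(=O)C1C(C)C(C)C(=O)C(C)(Br)C1=O | intermediate
6 | methyl 5-bromo-3,5,6-trimethyl-2,4-dioxocyclohexane-1-carboxylate (diastereomer mixture, not isolated) | COC(=O)C1C(C)C(C)(Br)C(=O)C(C)C1=O | intermediate
7 | methyl 2,4-dihydroxy-3,5,6-trimethylbenzoate | COC(=O)c1c(C)c(C)c(O)c(C)c1O | intermediate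
8 | 2,5-dimethylresorcinol (2,5-dimethylbenzene-1,3-diol) | Cc1cc(O)c(C)c(O)c1 | starting material
9 | N-(2,4-dihydroxy-3,6-dimethylbenzylidene)-N-methylmethanaminium chloride (not isolated) | C[N+](C)=Cc1c(C)cc(O)c(C)c1O.[Cl-] | intermediate
10 | 2,4-dihydroxy-3,6-dimethylbenzaldehyde | O=Cc1c(C)cc(O)c(C)c1O | intermediate
11 | 2,4-bis(benzyloxy)-3,6-dimethylbenzaldehyde | O=Cc1c(C)cc(OCc2ccccc2)c(C)c1OCc1ccccc1 | intermediate
12 | 2,4-bis(benzyloxy)-3,6-dimethylbenzoic acid | OC(=O)c1c(C)cc(OCc2ccccc2)c(C)c1OCc1ccccc1 | intermediate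
13 | 2,4-bis(benzyloxy)-3,6-dimethylbenzoic trifluoroacetic anhydride (not isolated) | O=C(OC(=O)C(F)(F)F)c1c(C)cc(OCc2ccccc2)c(C)c1OCc1ccccc1 | intermediate
14 | methyl 4-{[2,4-bis(benzyloxy)-3,6-dimethylbenzoyl]oxy}-2-hydroxy-3,5,6-trimethylbenzoate | COC(=O)c1c(C)c(C)c(OC(=O)c2c(C)cc(OCc3ccccc3)c(C)c2OCc2ccccc2)c(C)c1O | intermediate
15 | methyl 4-{[2,4-bis(benzyloxy)-3,6-dimethylbenzoyl]oxy}-2-methoxy-3,5,6-trimethylbenzoate | COC(=O)c1c(C)c(C)c(OC(=O)c2c(C)cc(OCc3ccccc3)c(C)c2OCc2ccccc2)c(C)c1OC | intermediate
16 | 4-{[2,4-bis(benzyloxy)-3,6-dimethylbenzoyl]oxy}-2-methoxy-3,5,6-trimethylbenzoic acid | OC(=O)c1c(C)c(C)c(OC(=O)c2c(C)cc(OCc3ccccc3)c(C)c2OCc2ccccc2)c(C)c1OC | intermediate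
17 | 4-{[2,4-bis(benzyloxy)-3,6-dimethylbenzoyl]oxy}-2-methoxy-3,5,6-trimethylbenzoic trifluoroacetic anhydride (not isolated) | O=C(OC(=O)C(F)(F)F)c1c(C)c(C)c(OC(=O)c2c(C)cc(OCc3ccccc3)c(C)c2OCc2ccccc2)c(C)c1OC | intermediate
18 | 4-formyl-3-hydroxy-2,5-dimethylphenyl 4-{[2,4-bis(benzyloxy)-3,6-dimethylbenzoyl]oxy}-2-methoxy-3,5,6-trimethylbenzoate | O=Cc1c(C)cc(OC(=O)c2c(C)c(C)c(OC(=O)c3c(C)cc(OCc4ccccc4)c(C)c3OCc3ccccc3)c(C)c2OC)c(C)c1O | intermediate
19 | 4-formyl-3-methoxy-2,5-dimethylphenyl 4-{[2,4-bis(benzyloxy)-3,6-dimethylbenzoyl]oxy}-2-methoxy-3,5,6-trimethylbenzoate | COc1c(C)c(OC(=O)c2c(C)c(C)c(OC(=O)c3c(C)cc(OCc4ccccc4)c(C)c3OCc3ccccc3)c(C)c2OC)cc(C)c1C=O | intermediate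
20 | 4-[(4-{[2,4-bis(benzyloxy)-3,6-dimethylbenzoyl]oxy}-2-methoxy-3,5,6-trimethylbenzoyl)oxy]-2-methoxy-3,6-dimethylbenzoic acid | COc1c(C)c(OC(=O)c2c(C)c(C)c(OC(=O)c3c(C)cc(OCc4ccccc4)c(C)c3OCc3ccccc3)c(C)c2OC)cc(C)c1C(=O)O | intermediate
21 | 4-({4-[(2,4-dihydroxy-3,6-dimethylbenzoyl)oxy]-2-methoxy-3,5,6-trimethylbenzoyl}oxy)-2-methoxy-3,6-dimethylbenzoic acid | COc1c(C)c(OC(=O)c2c(C)c(C)c(OC(=O)c3c(C)cc(O)c(C)c3O)c(C)c2OC)cc(C)c1C(=O)O | target

**Step count and risks**
Total step count: 12. Longest linear sequence: 10 steps (steps 3, 4, 5, 6, 7, 8, 9, 10, 11, 12, from 8); the line from 1 and 2 is 9 steps.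

Steps most likely to fail:

Step 8. Iodide may also dealkylate at the benzylic carbons of the ring C ethers or at the O-methyl group next to the carboxyl, both helped by lithium chelation, or the ester cleavage may stall, so that protecting groups are lost or conversion stays incomplete. The fallback changes the ester instead of the cleavage reagent; it sets out from 7 and comes back at 16. Saponification of 7 (KOH, DMSO/H2O, 90 °C, cold acidification) would give 2,4-dihydroxy-3,5,6-trimethylbenzoic acid F1. Alkylation of the carboxylate alone (allyl bromide, KHCO3, DMF, rt) would give prop-2-enyl 2,4-dihydroxy-3,5,6-trimethylbenzoate F2. Esterification with 12 as in step 6, again through 13, would give prop-2-enyl 4-{[2,4-bis(benzyloxy)-3,6-dimethylbenzoyl]oxy}-2-hydroxy-3,5,6-trimethylbenzoate F3. Methylation as in step 7 would give prop-2-enyl 4-{[2,4-bis(benzyloxy)-3,6-dimethylbenzoyl]oxy}-2-methoxy-3,5,6-trimethylbenzoate F4. Allyl transfer to morpholine with catalytic Pd(PPh3)4 (zerovalent palladium) in THF at rt would then free acid 16 without touching benzyl ethers or the aryl ester.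

Step 2. Bromine may stay parked on the fully substituted C3 carbon, or bromide may demethylate the ester at the temperature needed for elimination, so that the arene is lost through decarboxylation. The fallback leaves halogen chemistry for direct hydride abstraction; it sets out from 4 and comes back at 7. DDQ (1.2 equiv) in dioxane at reflux should take hydride from C6 of the enolised dione and a proton from C5, and the dienone tautomerises to 7. This path makes no new compound (none F0).

Step 6. Acyl transfer to a hydroxyl flanked by two methyl groups may be slower than trifluoroacetylation of that hydroxyl or than acid-promoted loss of benzyl groups from the activated acid. The fallback separates activation from coupling and uses an anionic nucleophile; it sets out from 12 and comes back at 14. Oxalyl chloride with catalytic DMF in CH2Cl2 would give 2,4-bis(benzyloxy)-3,6-dimethylbenzoyl chloride F5. The monosodium phenoxide of 7 (NaH, 1.0 equiv, THF, 0 °C), formed at the more acidic, non-chelated O4, would be acylated by F5 to give 14.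

**Further compounds**
F1 | step 8 | 2,4-dihydroxy-3,5,6-trimethylbenzoic acid | OC(=O)c1c(C)c(C)c(O)c(C)c1O
F2 | step 8 | prop-2-enyl 2,4-dihydroxy-3,5,6-trimethylbenzoate | C=CCOC(=O)c1c(C)c(C)c(O)c(C)c1O
F3 | step 8 | prop-2-enyl 4-{[2,4-bis(benzyloxy)-3,6-dimethylbenzoyl]oxy}-2-hydroxy-3,5,6-trimethylbenzoate | C=CCOC(=O)c1c(C)c(C)c(OC(=O)c2c(C)cc(OCc3ccccc3)c(C)c2OCc2ccccc2)c(C)c1O
F4 | step 8 | prop-2-enyl 4-{[2,4-bis(benzyloxy)-3,6-dimethylbenzoyl]oxy}-2-methoxy-3,5,6-trimethylbenzoate | C=CCOC(=O)c1c(C)c(C)c(OC(=O)c2c(C)cc(OCc3ccccc3)c(C)c2OCc2ccccc2)c(C)c1OC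
F0 | step 2 | none | none
F5 | step 6 | 2,4-bis(benzyloxy)-3,6-dimethylbenzoyl chloride | O=C(Cl)c1c(C)cc(OCc2ccccc2)c(C)c1OCc1ccccc1
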